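**Retrosynthetic overview**

1. The strategy rests on ring A, the 4-oxy-cyclopent-2-enone C8–C9–C10–C11–C12 (C9 ketone, C10–Cl, C12 tertiary ether oxygen): it is the aldol of a cis-enedione, and C12 with its oxygen can be the lactone carbonyl of a (Z)-4-chloro-5-ylidenebutenolide whose ring oxygen ends as the C9 ketone.
2. Key disconnection, one operation: C12–C13 (allyl), C8–C12 (ring A, aldol) and O–C6 (ring B, the oxolane O/C12/C8/C7/C6, by opening of a C5–C6 cis-epoxide) lead back to ylidenebutenolide 20 and allylmagnesium bromide 21; ring A forms first, ring B second.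
3. 20 is cut at C8=C9 (vinylogous Mukaiyama aldol, then dehydration) into 4-chloro-2-silyloxyfuran 17 (from tetronic acid) and the α-silyloxy epoxy aldehyde 14.
4. 14: C8 by ozonolysis of a vinyl group, C7 by Felkin–Anh vinyl addition to a cis-epoxy aldehyde, C5/C6 by Sharpless epoxidation of a (Z)-allylic alcohol, C5=C6 by a Z-Wittig reaction of the C1–C5 phosphonium salt.
5. After the key step: ozonolysis of the allyl terminus, Z-Wittig with the hexyl ylide (C14=C15), then exchange of the C7 silyl ether for acetate.

Key step: step 13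

Remark on the chemistry: atoms carry the numbers of the target chain (C1 ester carbon to C20) throughout; the 6,7-relationship needed in 20 is anti (erythro), which a hydroxyl-directed epoxidation of a (Z)-allylic C7 alcohol would not give, so the epoxide is made first and C7 second; enolates and alkoxides that form in the flask are listed in their protonated forms.

**Route**

Step 1
Reactants: 1 methyl 5-bromopentanoate; 2 triphenylphosphine
Product: 3 (5-methoxy-5-oxopentyl)triphenylphosphonium bromide
Conditions: MeCN, reflux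
Reagents that add atoms: none
Why: SN2 quaternisation of triphenylphosphine by the primary bromide (phosphonium salt formation) should be clean, the ester being inert.

Step 2
Reactants: 3 (5-methoxy-5-oxopentyl)triphenylphosphonium bromide; 4 (tert-butyldimethylsilyloxy)acetaldehyde
Product: 6 methyl (5Z)-7-[(tert-butyldimethylsilyl)oxy]hept-5-enoate, via phosphorus ylide 5 (not isolated)
Conditions: NaN(SiMe3)2, THF, −78 °C; then 4, −78 °C → rt
Reagents that add atoms: none
Why: A salt-free Wittig reaction of a non-stabilised ylide with an aldehyde is Z-selective and should set the C5=C6 cis alkene, the ylide being made and used cold so that it does not acylate itself at the ester.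

Step 3
Reactants: 6 methyl (5Z)-7-[(tert-butyldimethylsilyl)oxy]hept-5-enoate
Product: 7 methyl (5Z)-7-hydroxyhept-5-enoate
Conditions: camphorsulfonic acid (cat.), MeOH, 0 °C → rt
Reagents that add atoms: none
Why: Acid-catalysed methanolysis of a primary allylic silyl ether (silyl transfer to methanol) is fast and should leave the methyl ester and the Z-alkene untouched.

Step 4
Reactants: 7 methyl (5Z)-7-hydroxyhept-5-enoate
Product: 8 methyl 4-[(2R,3S)-3-(hydroxymethyl)oxiran-2-yl]butanoate
Conditions: Ti(OiPr)4 (cat.), L-(+)-diethyl tartrate (cat.), t-BuOOH, 4 Å MS, CH2Cl2, −20 °C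
Reagents that add atoms: tert-butyl hydroperoxide, CC(C)(C)OO
Why: Sharpless asymmetric epoxidation of a primary (Z)-allylic alcohol with the L-(+)-tartrate catalyst should deliver oxygen to the face that gives the (2S,3R)-epoxy alcohol in glycidol numbering, that is C5 R and C6 S, the cis geometry being carried over from the alkene.

Step 5
Reactants: 8 methyl 4-[(2R,3S)-3-(hydroxymethyl)oxiran-2-yl]butanoate
Product: 9 methyl 4-[(2R,3R)-3-formyloxiran-2-yl]butanoate
Conditions: TEMPO (cat.), PhI(OAc)2, CH2Cl2, rt
Reagents that add atoms: none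
Why: Oxoammonium (TEMPO) oxidation of the primary alcohol runs without base, so the cis-epoxy aldehyde should form without epimerisation at C6 or opening of the epoxide.

Step 6
Reactants: 9 methyl 4-[(2R,3R)-3-formyloxiran-2-yl]butanoate; 10 vinylmagnesium bromide
Product: 11 methyl 4-[(2R,3S)-3-[(1S)-1-hydroxyprop-2-en-1-yl]oxiran-2-yl]butanoate
Conditions: THF, −78 °C; then aq NH4Cl
Reagents that add atoms: none
Why: Grignard addition to the aldehyde at −78 °C (ester untouched) should follow the polar Felkin–Anh/Cornforth model in weakly chelating THF, the nucleophile passing the C6 hydrogen with the epoxide C–O bond anti and the cis C5 substituent shielding the other face, which gives the 6,7-anti (erythro) carbinol with C7 S.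

Step 7
Reactants: 11 methyl 4-[(2R,3S)-3-[(1S)-1-hydroxyprop-2-en-1-yl]oxiran-2-yl]butanoate
Product: 12 methyl 4-[(2R,3R)-3-[(1S)-1-[(tert-butyldimethylsilyl)oxy]prop-2-en-1-yl]oxiran-2-yl]butanoate
Conditions: TBSCl, imidazole, DMF, rt
Reagents that add atoms: tert-butyldimethylsilyl chloride, CC(C)(C)[Si](C)(C)Cl
Why: Silylation of the secondary alcohol with the silyl chloride and imidazole is a standard protection that is mild enough for the epoxide and turns the C7 oxygen into a poor leaving group for the later enolate chemistry.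

Step 8
Reactants: 12 methyl 4-[(2R,3R)-3-[(1S)-1-[(tert-butyldimethylsilyl)oxy]prop-2-en-1-yl]oxiran-2-yl]butanoate
Product: 14 methyl 4-[(2R,3R)-3-[(1R)-1-[(tert-butyldimethylsilyl)oxy]-2-oxoethyl]oxiran-2-yl]butanoate, via ozonide 13 (not isolated)
Conditions: O3, CH2Cl2, −78 °C; then PPh3, −78 °C → rt
Reagents that add atoms: ozone, [O-][O+]=O
Why: Ozonolysis of the only alkene with reduction of the ozonide by triphenylphosphine should give the C8 aldehyde under neutral conditions, so that the α-silyloxy centre C7 does not epimerise, and the aldehyde is used directly.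

Step 9
Reactants: 15 tetronic acid
Product: 16 4-chlorofuran-2(5H)-one
Conditions: (COCl)2, DMF (cat.), CH2Cl2, 0 °C → rt
Reagents that add atoms: oxalyl chloride, O=C(Cl)C(=O)Cl
Why: Vilsmeier-type activation of the enol of the vinylogous acid followed by addition–elimination of chloride should convert tetronic acid into the vinylogous acid chloride.

Step 10
Reactants: 16 4-chlorofuran-2(5H)-one
Product: 17 tert-butyl[(4-chlorofuran-2-yl)oxy]dimethylsilane
Conditions: TBSOTf, Et3N, CH2Cl2, 0 °C
Reagents that add atoms: tert-butyldimethylsilyl trifluoromethanesulfonate, CC(C)(C)[Si](C)(C)OS(=O)(=O)C(F)(F)F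
Why: Soft enolisation at C5 of the butenolide and O-silylation should give the aromatic 2-silyloxyfuran, the usual nucleophile of vinylogous aldol chemistry.

Step 11
Reactants: 14 methyl 4-[(2R,3R)-3-[(1R)-1-[(tert-butyldimethylsilyl)oxy]-2-oxoethyl]oxiran-2-yl]butanoate; 17 tert-butyl[(4-chlorofuran-2-yl)oxy]dimethylsilane
Product: 18 methyl 4-[(2R,3R)-3-[(1S)-1-[(tert-butyldimethylsilyl)oxy]-2-(3-chloro-5-oxo-2,5-dihydrofuran-2-yl)-2-hydroxyethyl]oxiran-2-yl]butanoate (both epimers at C8 and at C9)
Conditions: BF3·OEt2, CH2Cl2, −78 °C; then aq NaHCO3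
Reagents that add atoms: none
Why: The vinylogous Mukaiyama aldol reaction of a 2-silyloxyfuran with an aldehyde should form the C8–C9 bond at the furan 5-position, the two new centres needing no control because the next step removes both, and the short cold exposure to the Lewis acid should spare the epoxide.

Step 12
Reactants: 18 aldol adduct (both epimers at C8 and at C9)
Product: 20 methyl 4-[(2R,3R)-3-[(1S,2Z)-1-[(tert-butyldimethylsilyl)oxy]-2-(3-chloro-5-oxofuran-2(5H)-ylidene)ethyl]oxiran-2-yl]butanoate, via C8 mesylate 19 (not isolated)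
Conditions: MsCl, Et3N, CH2Cl2, −20 °C → rt
Reagents that add atoms: none
Why: Mesylation of the C8 alcohol and E1cB elimination through the aromatic 2-oxidofuran (the acidic C9–H is removed by triethylamine) should give the γ-ylidenebutenolide, the Z isomer prevailing because the E isomer would press the side chain against the C10 chlorine.

Step 13
Reactants: 20 (Z)-4-chloro-5-ylidenebutenolide (5R,6R,7S); 21 allylmagnesium bromide
Product: 25 methyl (5R)-5-acetoxy-5-[(2S,3S,3aS,6aR)-6a-allyl-3-[(tert-butyldimethylsilyl)oxy]-5-chloro-4-oxo-3,3a,4,6a-tetrahydro-2H-cyclopenta[b]furan-2-yl]pentanoate, via open cis-enedione enolate 22 (not isolated), via 4-hydroxycyclopentenone aldolate 23 (not isolated), via bicyclic C5 alkoxide 24 (not isolated)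
Conditions: 21 (1.05 equiv), CeCl3 (dried), THF, −78 °C, premixed; 20 added, −78 → 0 °C; then Ac2O, DMAP (cat.), 0 °C
Reagents that add atoms: acetic anhydride, CC(=O)OC(C)=O
Why: The allylcerium reagent adds 1,2 to the enol-lactone carbonyl C12 and the tetrahedral alkoxide opens to the C12 ketone and the C8=C9 enolate of a cis-enedione (Fujimoto–Belleau-type alkylative opening of an enol lactone), the two partners being held together by the C10=C11 alkene. Ring A then closes by the intramolecular aldol C8→C12 (5-(enolendo)-exo-trig, the mode of the classical 1,4-diketone cyclopentenone closure) to the aldolate 23, and ring B closes by 5-exo-tet attack of that alkoxide on C6 of the cis-epoxide with inversion, which leaves C5 untouched and frees the C5 alkoxide 24, trapped as the acetate before it can lactonise onto the C1 ester. The closest known reactions are the addition of organometallic reagents to γ-ylidenebutenolides to give 4-hydroxycyclopent-2-enones and the base-mediated 5-exo cyclisation of epoxy alcohols. C8 and C12 are set together: only an aldolate with the C12 oxygen cis to the C8 side chain can reach C6, the aldol is reversible so the other aldolates return through the open enolate, and of the two cis aldolates the one that puts the C7 silyloxy group and the C5 chain on the convex face of the bicycle (8S,12R) should close faster, while C6 is set by inversion and C5 by retention of the epoxide carbons. The step needs attack at C12 and not at the C1 methyl ester, at C10–Cl or at C8 of the dienoate, and only one addition: the enol-lactone carbonyl is the most electrophilic acyl group of the substrate, the oxophilic and weakly basic organocerium is used in near-stoichiometric amount at −78 °C, and the ketone that is set free is captured at once by the internal enolate. Closure through the tertiary alkoxide and not through the enolate oxygen is expected because the alkoxide is the stronger nucleophile.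

Step 14
Reactants: 25 C5-acetoxy C7-silyloxy allyl bicycle
Product: 27 methyl (5R)-5-acetoxy-5-[(2S,3S,3aS,6aR)-3-[(tert-butyldimethylsilyl)oxy]-5-chloro-4-oxo-6a-(2-oxoethyl)-3,3a,4,6a-tetrahydro-2H-cyclopenta[b]furan-2-yl]pentanoate, via ozonide 26 (not isolated)
Conditions: O3, CH2Cl2, −78 °C (Sudan Red 7B end point); then PPh3, −78 °C → rt
Reagents that add atoms: ozone, [O-][O+]=O
Why: Ozonolysis should be selective for the electron-rich monosubstituted alkene of the allyl group over the chlorine-bearing, carbonyl-conjugated C10=C11 alkene when ozone is dosed to an indicator end point, and reduction of the ozonide gives the C14 aldehyde.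

Step 15
Reactants: 27 C14 aldehyde; 28 hexyltriphenylphosphonium bromide
Product: 30 methyl (5R)-5-acetoxy-5-[(2S,3S,3aS,6aR)-3-[(tert-butyldimethylsilyl)oxy]-5-chloro-6a-[(2Z)-oct-2-en-1-yl]-4-oxo-3,3a,4,6a-tetrahydro-2H-cyclopenta[b]furan-2-yl]pentanoate, via hexylidene ylide 29 (not isolated)
Conditions: NaN(SiMe3)2, THF, −78 °C; then 27, −78 → 0 °C
Reagents that add atoms: none
Why: The salt-free Wittig reaction of the non-stabilised hexylidene ylide with the aldehyde at −78 °C is Z-selective and should set the C14=C15 cis alkene, the aldehyde reacting far faster than the enone carbonyl or the acetate, and one equivalent of ylide at low temperature limiting enolisation.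

Step 16
Reactants: 30 C7 silyl ether with the full C13–C20 chain
Product: 31 methyl (5R)-5-acetoxy-5-[(2R,3S,3aS,6aR)-5-chloro-3-hydroxy-6a-[(2Z)-oct-2-en-1-yl]-4-oxo-3,3a,4,6a-tetrahydro-2H-cyclopenta[b]furan-2-yl]pentanoate
Conditions: HF·pyridine, pyridine, THF, 0 °C → rt
Reagents that add atoms: none
Why: Fluoride-mediated cleavage of the silyl ether with buffered HF·pyridine is mildly acidic, so the β-hydroxy ketone that is uncovered is not exposed to base and should not eliminate.

Step 17
Reactants: 31 C7 alcohol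
Product: 32 methyl (5R)-5-acetoxy-5-[(2S,3S,3aS,6aR)-3-acetoxy-5-chloro-6a-[(2Z)-oct-2-en-1-yl]-4-oxo-3,3a,4,6a-tetrahydro-2H-cyclopenta[b]furan-2-yl]pentanoate (target)
Conditions: Ac2O, pyridine, DMAP (cat.), CH2Cl2, 0 °C
Reagents that add atoms: acetic anhydride, CC(=O)OC(C)=O
Why: Nucleophile-catalysed acetylation of the secondary C7 alcohol completes the target, elimination of the β-acetoxy group being disfavoured because the new alkene would sit at the ring fusion, and the reaction is kept cold and short.

**Compound list**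

1 | methyl 5-bromopentanoate | COC(=O)CCCCBr | starting material
2 | triphenylphosphine | c1ccc(cc1)P(c1ccccc1)c1ccccc1 | starting material
3 | (5-methoxy-5-oxopentyl)triphenylphosphonium bromide | COC(=O)CCCC[P+](c1ccccc1)(c1ccccc1)c1ccccc1.[Br-] | intermediate
4 | (tert-butyldimethylsilyloxy)acetaldehyde | O=CCO[Si](C)(C)C(C)(C)C | starting material
5 | methyl 5-(triphenylphosphoranylidene)pentanoate (ylide, not isolated) | COC(=O)CCCC=P(c1ccccc1)(c1ccccc1)c1ccccc1 | intermediate
6 | methyl (5Z)-7-[(tert-butyldimethylsilyl)oxy]hept-5-enoate | COC(=O)CCC/C=C\CO[Si](C)(C)C(C)(C)C | intermediate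
7 | methyl (5Z)-7-hydroxyhept-5-enoate | COC(=O)CCC/C=C\CO | intermediate
8 | methyl 4-[(2R,3S)-3-(hydroxymethyl)oxiran-2-yl]butanoate (cis-epoxide, 5R,6S) | OC[C@@H]1O[C@@H]1CCCC(=O)OC | intermediate
9 | methyl 4-[(2R,3R)-3-formyloxiran-2-yl]butanoate (cis-epoxy aldehyde, 5R,6R) | O=C[C@@H]1O[C@@H]1CCCC(=O)OC | intermediate
10 | vinylmagnesium bromide | C=C[Mg]Br | starting material
11 | methyl 4-[(2R,3S)-3-[(1S)-1-hydroxyprop-2-en-1-yl]oxiran-2-yl]butanoate (6,7-anti; 5R,6S,7S) | C=C[C@H](O)[C@@H]1O[C@@H]1CCCC(=O)OC | intermediate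
12 | methyl 4-[(2R,3R)-3-[(1S)-1-[(tert-butyldimethylsilyl)oxy]prop-2-en-1-yl]oxiran-2-yl]butanoate | C=C[C@H](O[Si](C)(C)C(C)(C)C)[C@@H]1O[C@@H]1CCCC(=O)OC | intermediate
13 | ozonide of 12 (1,2,4-trioxolan-3-yl in place of the vinyl group; not isolated) | C1OC(OO1)[C@H](O[Si](C)(C)C(C)(C)C)[C@@H]2O[C@@H]2CCCC(=O)OC | intermediate
14 | methyl 4-[(2R,3R)-3-[(1R)-1-[(tert-butyldimethylsilyl)oxy]-2-oxoethyl]oxiran-2-yl]butanoate | O=C[C@H](O[Si](C)(C)C(C)(C)C)[C@@H]1O[C@@H]1CCCC(=O)OC | intermediate
15 | tetronic acid (furan-2,4(3H,5H)-dione) | O=C1CC(=O)CO1 | starting material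
16 | 4-chlorofuran-2(5H)-one | O=C1C=C(Cl)CO1 | intermediate
17 | tert-butyl[(4-chlorofuran-2-yl)oxy]dimethylsilane | CC(C)(C)[Si](C)(C)Oc1cc(Cl)co1 | intermediate
18 | methyl 4-[(2R,3R)-3-[(1S)-1-[(tert-butyldimethylsilyl)oxy]-2-(3-chloro-5-oxo-2,5-dihydrofuran-2-yl)-2-hydroxyethyl]oxiran-2-yl]butanoate (both epimers at C8 and C9) | O=C1C=C(Cl)C(O1)C(O)[C@H](O[Si](C)(C)C(C)(C)C)[C@@H]2O[C@@H]2CCCC(=O)OC | intermediate
19 | C8 methanesulfonate of 18 (not isolated) | O=C1C=C(Cl)C(O1)C(OS(C)(=O)=O)[C@H](O[Si](C)(C)C(C)(C)C)[C@@H]2O[C@@H]2CCCC(=O)OC | intermediate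
20 | methyl 4-[(2R,3R)-3-[(1S,2Z)-1-[(tert-butyldimethylsilyl)oxy]-2-(3-chloro-5-oxofuran-2(5H)-ylidene)ethyl]oxiran-2-yl]butanoate (key-step precursor; 5R,6R,7S) | O=C1C=C(Cl)/C(=C/[C@H](O[Si](C)(C)C(C)(C)C)[C@@H]2O[C@@H]2CCCC(=O)OC)O1 | intermediate
21 | allylmagnesium bromide | C=CC[Mg]Br | starting material
22 | methyl 4-[(2R,3R)-3-[(1S,4E)-1-[(tert-butyldimethylsilyl)oxy]-4-chloro-3,6-dioxonona-4,8-dien-1-yl]oxiran-2-yl]butanoate (open cis-enedione, present as its C8=C9 enolate; not isolated) | C=CCC(=O)/C=C(Cl)\C(=O)C[C@H](O[Si](C)(C)C(C)(C)C)[C@@H]1O[C@@H]1CCCC(=O)OC | intermediate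
23 | 4-allyl-2-chloro-4-hydroxycyclopent-2-enone carrying at C8 the C7 silyloxy/C5–C6 epoxide chain (5R,6R,7S,8S,12R; present as its C12 alkoxide; not isolated) | C=CC[C@]1(O)C=C(Cl)C(=O)[C@H]1[C@H](O[Si](C)(C)C(C)(C)C)[C@@H]2O[C@@H]2CCCC(=O)OC | intermediate
24 | methyl (5R)-5-hydroxy-5-[(2S,3S,3aS,6aR)-6a-allyl-3-[(tert-butyldimethylsilyl)oxy]-5-chloro-4-oxo-3,3a,4,6a-tetrahydro-2H-cyclopenta[b]furan-2-yl]pentanoate (free C5 alcohol, present as its alkoxide; not isolated) | C=CC[C@]12C=C(Cl)C(=O)[C@H]1[C@H](O[Si](C)(C)C(C)(C)C)[C@H]([C@@H](CCCC(=O)OC)O)O2 | intermediate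
25 | methyl (5R)-5-acetoxy-5-[(2S,3S,3aS,6aR)-6a-allyl-3-[(tert-butyldimethylsilyl)oxy]-5-chloro-4-oxo-3,3a,4,6a-tetrahydro-2H-cyclopenta[b]furan-2-yl]pentanoate | C=CC[C@]12C=C(Cl)C(=O)[C@H]1[C@H](O[Si](C)(C)C(C)(C)C)[C@H]([C@@H](CCCC(=O)OC)OC(C)=O)O2 | intermediate
26 | ozonide of 25 (1,2,4-trioxolan-3-ylmethyl on C12; not isolated) | C3OC(OO3)C[C@]12C=C(Cl)C(=O)[C@H]1[C@H](O[Si](C)(C)C(C)(C)C)[C@H]([C@@H](CCCC(=O)OC)OC(C)=O)O2 | intermediate
27 | methyl (5R)-5-acetoxy-5-[(2S,3S,3aS,6aR)-3-[(tert-butyldimethylsilyl)oxy]-5-chloro-4-oxo-6a-(2-oxoethyl)-3,3a,4,6a-tetrahydro-2H-cyclopenta[b]furan-2-yl]pentanoate | O=CC[C@]12C=C(Cl)C(=O)[C@H]1[C@H](O[Si](C)(C)C(C)(C)C)[C@H]([C@@H](CCCC(=O)OC)OC(C)=O)O2 | intermediate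
28 | hexyltriphenylphosphonium bromide | CCCCCC[P+](c1ccccc1)(c1ccccc1)c1ccccc1.[Br-] | starting material
29 | hexylidenetriphenylphosphorane (ylide, not isolated) | CCCCCC=P(c1ccccc1)(c1ccccc1)c1ccccc1 | intermediate
30 | methyl (5R)-5-acetoxy-5-[(2S,3S,3aS,6aR)-3-[(tert-butyldimethylsilyl)oxy]-5-chloro-6a-[(2Z)-oct-2-en-1-yl]-4-oxo-3,3a,4,6a-tetrahydro-2H-cyclopenta[b]furan-2-yl]pentanoate | CCCCC/C=C\C[C@]12C=C(Cl)C(=O)[C@H]1[C@H](O[Si](C)(C)C(C)(C)C)[C@H]([C@@H](CCCC(=O)OC)OC(C)=O)O2 | intermediate
31 | methyl (5R)-5-acetoxy-5-[(2R,3S,3aS,6aR)-5-chloro-3-hydroxy-6a-[(2Z)-oct-2-en-1-yl]-4-oxo-3,3a,4,6a-tetrahydro-2H-cyclopenta[b]furan-2-yl]pentanoate | CCCCC/C=C\C[C@]12C=C(Cl)C(=O)[C@H]1[C@H](O)[C@H]([C@@H](CCCC(=O)OC)OC(C)=O)O2 | intermediate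
32 | methyl (5R)-5-acetoxy-5-[(2S,3S,3aS,6aR)-3-acetoxy-5-chloro-6a-[(2Z)-oct-2-en-1-yl]-4-oxo-3,3a,4,6a-tetrahydro-2H-cyclopenta[b]furan-2-yl]pentanoate (5R,6S,7S,8S,12R) | CCCCC/C=C\C[C@]12C=C(Cl)C(=O)[C@H]1[C@H](OC(C)=O)[C@H]([C@@H](CCCC(=O)OC)OC(C)=O)O2 | target

**Step count and risks**

Total step count: 17. Longest linear sequence: 15 (steps 1–8 and 11–17; steps 9 and 10 form the side branch).

Steps most likely to fail:

Step 13 (greatest risk). What may go wrong: a second allyl addition (to the freed C12 ketone or to the C1 ester); loss of the C7 silyloxy group from the enolate by β-elimination; or stalling at the aldolate because the hindered metal alkoxide opens the epoxide too slowly, so that the acetylation caps the tertiary alkoxide instead. The fallback sets out from 20 and comes back at 25, and it separates the events. The allyl addition is run as above but quenched with acetic acid at −78 °C, and the 4-allyl-4-hydroxycyclopentenone F1 is isolated as a mixture at C8 and C12. Ring B is then closed in a separate step by the known acid-catalysed 5-exo cyclisation of an epoxy alcohol (camphorsulfonic acid, CH2Cl2, 0 °C). The isomer with the C12 hydroxyl cis to the C8 chain should close, with its C8 epimer fed in through the enol, to give alcohol 24. This is acetylated without delay (Ac2O, pyridine, 0 °C) to 25.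

Step 6. What may go wrong: loss of facial selectivity if magnesium chelates the epoxide oxygen and the aldehyde, or epimerisation of the cis-epoxy aldehyde before the addition. The fallback sets out from 9 and comes back at 11. The addition is accepted as a mixture of 11 and its C7 epimer F2. The mixture is oxidised with Dess–Martin periodinane (CH2Cl2, 0 °C) to the single epoxy enone F3. This is reduced with Zn(BH4)2 (Et2O, −30 °C), the known chelation-controlled 1,2-reduction of α,β-epoxy ketones to anti (erythro) epoxy alcohols, which should return 11.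

Step 15. What may go wrong: the basic ylide enolises the β-alkoxy aldehyde so that the C12 ether oxygen is expelled and ring B opens; the ylide adds to the chloro-enone; or the Z-selectivity erodes. The fallback sets out from 25 and comes back at 30. The ozonolysis/Wittig pair is replaced by a Z-selective cross-metathesis of the allyl group of 25 with an excess of 1-heptene (THF, 35 °C). The catalyst is the cyclometalated ruthenium complex Ru(NO3)(=CH-C6H4-2-OiPr)(NHC), in which the NHC is C–H-activated 1-(1-adamantyl)-3-(2,6-diisopropylphenyl)imidazolin-2-ylidene. The reaction needs no base, should leave the electron-poor C10=C11 alkene alone, and gives 30 directly with loss of ethene; compounds 26, 27 and 29 are bypassed.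

**Further compounds**

F1 | step 13 | methyl 4-[(2R,3R)-3-[(S)-[(tert-butyldimethylsilyl)oxy](2-allyl-4-chloro-2-hydroxy-5-oxocyclopent-3-en-1-yl)methyl]oxiran-2-yl]butanoate, mixture at C8 and C12 | C=CCC1(O)C=C(Cl)C(=O)C1[C@H](O[Si](C)(C)C(C)(C)C)[C@@H]2O[C@@H]2CCCC(=O)OC
F2 | step 6 | methyl 4-[(2R,3S)-3-[(1R)-1-hydroxyprop-2-en-1-yl]oxiran-2-yl]butanoate (C7 epimer of 11) | C=C[C@@H](O)[C@@H]1O[C@@H]1CCCC(=O)OC
F3 | step 6 | methyl 4-[(2R,3R)-3-(prop-2-enoyl)oxiran-2-yl]butanoate | C=CC(=O)[C@@H]1O[C@@H]1CCCC(=O)OC
F0 | step 15 | none | none
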